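# Total synthesis of CNP0317149.1 by Ramberg–Bäcklund contraction of an eleven-membered sulfone

## The problem

Compound 33 is a melampolide-type germacranolide. A ten-membered carbocycle (C1–C10) is trans-fused along C6–C7 to an α-methylene-γ-butyrolactone (O6–C12(=O)–C11(=C13H2)). It carries a methacrylate on O8 and a methyl ester (C14) on C10.

The ring holds two trisubstituted alkenes of opposite ring geometry. C4=C5 is ring-trans. C1=C10 is ring-cis: C2 and C9 lie on one side and CO2Me lies opposite C2, so it is E by the sequence rule. Closing a medium ring around both alkenes is the main skeletal difficulty.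

The stereocentres C6, C7 and C8 (all R in 33) are contiguous. On the ring, O6 and C11 are trans and C11 and O8 are cis. In an extended C5–C9 chain this reads O6/C11 syn, C11/O8 anti and O6/O8 anti.

This array can be relayed along the chain. An oxygenated C8 can direct C–C bond formation at C7 through anti alkylation of a β-hydroxy ester dianion. The C7/C8 pair can then direct addition to a C6 aldehyde, because Felkin–Anh and 1,3-anti induction ask for the same face. A closed six-membered allylmetal transition state across C7–C8 is instead expected to give the C8 epimer.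

Several groups forbid strong base, nucleophilic sulfur and strong acid once they are present:
- the α-methylene lactone (thiols, amines and alkoxides add to C13);
- the methacrylate;
- the enoate (deprotonation at C2 deconjugates it);
- the allylic C6–O bond;
- the 1,5-diene (acid-induced transannular cyclisation).

A free C8 hydroxyl also lies within reach of both the C12 and the C14 carbonyl groups.

The feature that opens the key step is C10, an alkene carbon that bears an acidifying ester. With a sulfonyl group inserted between C1 and C10, C10 becomes the carbon of an α-sulfonyl ester. That position can be alkylated and chlorinated selectively under mild base, and it returns the C1=C10 enoate when the sulfonyl bridge is expelled.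

## Retrosynthesis

**33 ⇒ 32 ⇒ 31 ⇒ 30 ⇒ 29 (O8–acyl bond, O8–Si bond, oxidation level of C12).** The methacrylate is cut first because it survives neither alkoxide nor hydride. The alcohol 32 comes from the silyl ether 31. The lactone carbonyl of 31 is traced to the allylic lactol 30 and its methyl acetal 29. Cutting C11=C13 here instead would require lactone enolate chemistry next to an enoate with acidic C2 hydrogens. Masking C12 keeps C13 in place and removes the Michael acceptor. The forward steps must use only weak acid, a neutral allylic oxidant, buffered fluoride and a mild acylation.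

**29 ⇒ 27 (C1=C10, the key cut).** Re-inserting a sulfonyl group between C1 and C10, with chlorine on C10, gives the eleven-membered α-chloro sulfone 27. The neighbouring options close the ten-membered ring directly: olefination across C1=C10, or the C5–C6 and C7–C8 cuts discussed below. This cut moves ring closure to a ring one atom larger, with two long C–S bonds and without the ring-cis enoate. The alkene geometry then arises in a three-membered ring. Compound 27 has one alkene less and the same three stereocentres. The forward reaction needs a substrate whose only acidic C–H is on C1 and whose other groups tolerate alkoxide, hence the acetal and the silyl ether.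

**27 ⇒ 26 ⇒ 25 (C10–Cl, then C9–C10).** Chlorine goes onto the doubly activated C10–H of sulfone 26. The thiacycle itself is opened at C9–C10 to the acyclic sulfonyl ester triflate 25. Cutting S–C10 or S–C1 instead would need a thiol and a leaving group α to the ester in one molecule, which costs about three more steps. The C9–C10 cut uses the same C10 acidity three times: for ring closure, for chlorination and for the contraction. The price is a β-branched electrophile at C9. A triflate and high dilution are therefore required, and a C–S closure is held in reserve.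

**25 ⇒ 23 ⇒ 22 ⇒ 20 + 21 (S–C1).** The triflate and silyl ether of 25 come from the terminal diol 23. The sulfone comes from sulfide 22, which arises from the primary chloride 20 and methyl thioglycolate 21. This bimolecular SN2 at an unhindered carbon brings in S, C10 and C14 in one commercial reagent. It must follow all hydride and amide-base steps, because the ester of 21 would not survive them. It also needs the lactone masked, because thiolates add to C13.

**20 ⇒ 19 ⇒ 18 ⇒ 15 (acetal, oxidation level of C12, C11=C13).** Acetal 20 comes from lactol 19 and this from α-methylene lactone 18. The C11=C13 bond is cut back to the plain trans lactone 15. At that stage C11 is the only enolisable carbon in the molecule, so methylenation needs no selectivity.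

**15 ⇒ 13 ⇒ 11 + 3 (C5–C6).** Lactone 15 is the oxidation product of 1,4-diol 13. Cutting C5–C6 gives the lactol 11 (a masked C6 aldehyde) and the alkenyl iodide 3, used as its lithium derivative 12. Against a C6–C7 or C7–C8 cut, this one leaves C7 and C8 together in a small fragment. It sets C6 by open-chain induction in the reinforcing sense, and it carries the E alkene in from a stereodefined iodide. The precursors have nine and six carbons.

**11 ⇒ 10 ⇒ 9 ⇒ 8 ⇒ 6 ⇒ 4 + 5 (C7–C11).** Lactol 11 comes from lactone 10, the acetonide of diol 9. Diol 9 arises by reduction of the α-hydroxy ester 8. Ester 8 is formed when the allyl group of 6 is cleaved to a C12 alcohol that lactonises on the C6 ester. Cutting C7–C11 in 6 leads to dimethyl (S)-malate 4 and allyl bromide 5. With malate C1→C9, C2→C8, C3→C7 and C4→C6, the natural enantiomer has the configuration of C8 in 33. The anti alkylation then gives the C11/O8 relation of 33. Forming C7–C8 instead would have to create C8 as well.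

**3 ⇒ 1 (C4–CH3 and C5–I).** Iodide 3 comes from 5-chloropent-1-yne 1 by syn carbometalation. The chloride is the latent C1 electrophile, so C1 needs no protecting group.

## Roads not taken

**Alternative 1:** The cut is C5–C6 together with O6–C12.
- *Forward step.* The open-chain iodo aldehyde A1 would be treated with CrCl2 and catalytic NiCl2. The alkenylchromium at C5 adds to the C6 aldehyde, the ten-membered ring closes, and the C6 alkoxide lactonises on the C12 ester to give A2.
- *Merits.* The coupling is mild and tolerates ester, enoate and silyl ether. The C1=C10 geometry can be set beforehand in the open chain by an olefination. The C7/C8 pair could come from the same malate chemistry as here. The route would be several steps shorter and needs no sulfur detour.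
- *Weak points.* The ten-membered ring has to close with both alkenes in place. C6 is decided by a macrocyclic transition state, in which the open-chain Felkin preference need not hold. A large excess of chromium salt is needed at high dilution. A2 still lacks C13, and the lactone enolate would have to be formed beside an enoate with acidic C2 hydrogens.
- *Comparison.* Alternative 1 is better in step count and convergence. The chosen plan sets against it a C6 centre fixed before any ring strain is present, and a C13 installed while no competing acidic site exists.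

**Alternative 2:** The cut is C7–C8.
- *Forward step.* CrCl2 would convert the C13 bromide of butenolide aldehyde A3 into an allylchromium that attacks the tethered C8 aldehyde through C7, giving A4, which is identical with 32.
- *Merits.* One step makes the ring, C7, C8 and the exocyclic methylene. No masking of the lactone is needed, and the product is one acylation from 33. This is by far the shortest road.
- *Weak points.* In A3, C6 lies trans to C13 across C11=C7, so the allylmetal behaves as an E-crotyl type reagent. In a Zimmerman–Traxler chair with the aldehyde substituent equatorial, the C7/C8 relation is that of the C8 epimer of A4. The tether may override this, but the outcome cannot be predicted. Inversion at C8 of a ten-membered homoallylic alcohol is unattractive. C6 would have to be made enantioselectively as the only control element. The aldehyde of A3 has C9 hydrogens that are α to the carbonyl and attached to the enoate, so it should isomerise easily.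
- *Comparison.* If C8 came out correctly, Alternative 2 would be clearly superior. The chosen plan offers a C8 taken from the chiral pool and two relays of known sense, paid for with about twice the number of steps.

Key step: step 17

Assumption: the acetal carbon C12 (from 20 on) and C10 in 27 form as epimer mixtures that converge later, so one epimer is drawn (12S, 10R). The labile centres of the lactols, of 16, 17, 26 and 28 are written without descriptor.

Remark: descriptors at C7 and C8 change along the route only because substituent priorities change. The spatial arrangement is that of 33 throughout.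

## Steps

Step 1
Reactants: 1 5-chloropent-1-yne
Product: 3 (E)-5-chloro-1-iodo-2-methylpent-1-ene, via alkenyldimethylalane 2 (not isolated)
Conditions: Me3Al (2 equiv), Cp2ZrCl2 (0.2 equiv), CH2Cl2, 0 °C to rt; I2, THF, −30 to 0 °C
Reagents that add atoms: trimethylaluminium, C[Al](C)C; iodine, I-I
Why: Zirconium-catalysed (Negishi) carboalumination adds methyl and aluminium syn to the terminal alkyne with methyl on the inner carbon, and iodinolysis with retention gives the E iodide that fixes the C4=C5 geometry. The primary chloride is inert here and serves later as the C1 electrophile.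

Step 2
Reactants: 4 dimethyl (S)-malate; 5 allyl bromide
Product: 6 dimethyl (2S,3R)-2-hydroxy-3-(prop-2-en-1-yl)butanedioate
Conditions: LDA (2.2 equiv), THF, −78 to −20 °C; 5, −78 to −10 °C
Reagents that add atoms: none
Why: Fráter–Seebach alkylation: the chelated dilithio alkoxide enolate of the β-hydroxy ester is alkylated on the face away from the C9 ester substituent of C8 and should give the anti (2S,3R) product. This sets C7 from C8 in the relation C11/O8 anti that 33 requires.

Step 3
Reactants: 6 dimethyl (2S,3R)-2-hydroxy-3-(prop-2-en-1-yl)butanedioate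
Product: 8 methyl (2S)-2-hydroxy-2-[(3R)-2-oxooxolan-3-yl]acetate, via hydroxyethyl malate 7 (not isolated)
Conditions: O3, CH2Cl2/MeOH, −78 °C; NaBH4, −78 to 0 °C; TsOH·H2O (cat.), CH2Cl2, rt
Reagents that add atoms: ozone, [O-][O+]=O
Why: Ozonolysis with reductive work-up leaves C12 as a primary alcohol that closes on the nearer C6 ester (five-membered lactonisation), which differentiates C6 from C9. Doing this now avoids a later choice between a vinyl group and C4=C5 and removes the alkene before borane is used.

Step 4
Reactants: 8 methyl (2S)-2-hydroxy-2-[(3R)-2-oxooxolan-3-yl]acetate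
Product: 9 (3R)-3-[(1S)-1,2-dihydroxyethyl]oxolan-2-one
Conditions: BH3·SMe2 (1.05 equiv), THF, 0 °C to rt; NaBH4 (0.05 equiv); MeOH
Reagents that add atoms: none
Why: Hydroxyl-directed borane reduction of an α-hydroxy ester: the C8 alkoxyborane activates the C9 ester through a five-membered chelate, as in the regioselective reduction of malate diesters. The C6 carbonyl, which can only form a six-membered chelate, should be left.

Step 5
Reactants: 9 (3R)-3-[(1S)-1,2-dihydroxyethyl]oxolan-2-one
Product: 10 (3R)-3-[(4S)-2,2-dimethyl-1,3-dioxolan-4-yl]oxolan-2-one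
Conditions: Me2C(OMe)2, TsOH·H2O (cat.), acetone, rt
Reagents that add atoms: 2,2-dimethoxypropane, COC(C)(C)OC
Why: Ketalisation of a terminal 1,2-diol. Should acid let the C9 hydroxyl exchange with O12 at the C6 carbonyl, only the isomer with the free 1,2-diol can be ketalised, so the equilibrium drains to 10.

Step 6
Reactants: 10 (3R)-3-[(4S)-2,2-dimethyl-1,3-dioxolan-4-yl]oxolan-2-one
Product: 11 (3R)-3-[(4S)-2,2-dimethyl-1,3-dioxolan-4-yl]oxolan-2-ol (anomers)
Conditions: i-Bu2AlH (1.1 equiv), CH2Cl2, −78 °C; aq. potassium sodium tartrate
Reagents that add atoms: none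
Why: Partial reduction of a γ-lactone to the lactol, which is the masked C6 aldehyde with O12 as internal protecting group. The ketal is inert at this temperature.

Step 7
Reactants: 3 (E)-5-chloro-1-iodo-2-methylpent-1-ene; 11 (3R)-3-[(4S)-2,2-dimethyl-1,3-dioxolan-4-yl]oxolan-2-ol
Product: 13 (3S,4R,5E)-9-chloro-3-[(4S)-2,2-dimethyl-1,3-dioxolan-4-yl]-6-methylnon-5-ene-1,4-diol, via alkenyllithium 12 (not isolated)
Conditions: 3 (2.4 equiv), t-BuLi (4.8 equiv), Et2O, −78 °C; 11, THF, −78 to −20 °C
Reagents that add atoms: none
Why: Iodine–lithium exchange with retention, then 1,2-addition to the open hydroxy aldehyde form of the lactol (the first equivalent of 12 acts as base). C6 is set by Felkin–Anh attack anti to the branched C8 group, reinforced by 1,3-anti induction from O8 because C11 and O8 are anti, which gives O6/C11 syn as in 33. 12 cannot cyclise on its own chloride because the metal is trans to the chain.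

Step 8
Reactants: 13 (3S,4R,5E)-9-chloro-3-[(4S)-2,2-dimethyl-1,3-dioxolan-4-yl]-6-methylnon-5-ene-1,4-diol
Product: 15 (4S,5R)-5-[(1E)-5-chloro-2-methylpent-1-en-1-yl]-4-[(4S)-2,2-dimethyl-1,3-dioxolan-4-yl]oxolan-2-one, via lactol 14 (not isolated)
Conditions: TEMPO (0.2 equiv), PhI(OAc)2 (2.5 equiv), CH2Cl2, rt
Reagents that add atoms: none
Why: Oxoammonium-mediated oxidative lactonisation of a 1,4-diol: the unhindered primary C12 alcohol is oxidised first, O6 captures the aldehyde as lactol 14, and this is oxidised again, so the hindered allylic alcohol is tied up before it can react. C6 and C7 are untouched and the trans lactone results.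

Step 9
Reactants: 15 (4S,5R)-5-[(1E)-5-chloro-2-methylpent-1-en-1-yl]-4-[(4S)-2,2-dimethyl-1,3-dioxolan-4-yl]oxolan-2-one
Product: 18 (4S,5R)-5-[(1E)-5-chloro-2-methylpent-1-en-1-yl]-4-[(4S)-2,2-dimethyl-1,3-dioxolan-4-yl]-3-methylideneoxolan-2-one, via Mannich base 16 (not isolated), via methiodide 17 (not isolated)
Conditions: LDA (1.2 equiv), THF, −78 °C; CH2=NMe2 I, −78 °C to rt; MeI, MeOH, rt; aq. NaHCO3/CH2Cl2
Reagents that add atoms: N,N-dimethylmethyleneiminium iodide (Eschenmoser's salt), C=[N+](C)C.[I-]; iodomethane (into 17 only), CI
Why: Lactone α-methylenation by Mannich reaction of the lithium enolate, quaternisation and E1cB loss of trimethylamine. C11 is the only enolisable carbon at this stage, which is why C13 is introduced before ester and sulfone arrive.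

Step 10
Reactants: 18 (4S,5R)-5-[(1E)-5-chloro-2-methylpent-1-en-1-yl]-4-[(4S)-2,2-dimethyl-1,3-dioxolan-4-yl]-3-methylideneoxolan-2-one
Product: 19 (4S,5R)-5-[(1E)-5-chloro-2-methylpent-1-en-1-yl]-4-[(4S)-2,2-dimethyl-1,3-dioxolan-4-yl]-3-methylideneoxolan-2-ol (anomers)
Conditions: i-Bu2AlH (1.1 equiv), toluene, −78 °C; aq. potassium sodium tartrate
Reagents that add atoms: none
Why: 1,2-Reduction of an α-methylene lactone to the α-methylene lactol. The tetrahedral aluminate persists at low temperature, so neither over-reduction nor conjugate reduction is expected.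

Step 11
Reactants: 19 (4S,5R)-5-[(1E)-5-chloro-2-methylpent-1-en-1-yl]-4-[(4S)-2,2-dimethyl-1,3-dioxolan-4-yl]-3-methylideneoxolan-2-ol
Product: 20 (1S)-1-{(2R,3R,5S)-2-[(1E)-5-chloro-2-methylpent-1-en-1-yl]-5-methoxy-4-methylideneoxolan-3-yl}ethane-1,2-diol
Conditions: CSA (0.1 equiv), MeOH, 0 °C to rt
Reagents that add atoms: methanol, CO
Why: Acid-catalysed acetalisation through the allyl-stabilised oxocarbenium ion and cleavage of the terminal acetonide run under the same conditions, and the water released by the first reaction serves the second. Weak acid and short contact are meant to spare the allylic C6–O bond, and the C12 anomers are of no consequence.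

Step 12
Reactants: 20 (1S)-1-{(2R,3R,5S)-2-[(1E)-5-chloro-2-methylpent-1-en-1-yl]-5-methoxy-4-methylideneoxolan-3-yl}ethane-1,2-diol; 21 methyl thioglycolate
Product: 22 methyl 2-{[(4E)-5-{(2R,3R,5S)-3-[(1S)-1,2-dihydroxyethyl]-5-methoxy-4-methylideneoxolan-2-yl}-4-methylpent-4-en-1-yl]sulfanyl}acetate
Conditions: 21 (1.2 equiv), K2CO3, NaI (0.2 equiv), DMF, rt to 40 °C
Reagents that add atoms: none
Why: SN2 displacement of the unhindered primary chloride (iodide catalysis) by the soft thiolate of 21 brings in S, C10 and C14. No Michael acceptor is present because the lactone is masked, and carbonate does not affect the diol.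

Step 13
Reactants: 22 methyl 2-{[(4E)-5-{(2R,3R,5S)-3-[(1S)-1,2-dihydroxyethyl]-5-methoxy-4-methylideneoxolan-2-yl}-4-methylpent-4-en-1-yl]sulfanyl}acetate
Product: 23 methyl 2-{[(4E)-5-{(2R,3R,5S)-3-[(1S)-1,2-dihydroxyethyl]-5-methoxy-4-methylideneoxolan-2-yl}-4-methylpent-4-en-1-yl]sulfonyl}acetate
Conditions: (NH4)6Mo7O24·4H2O (0.1 equiv), 30% H2O2, MeOH, 0 °C to rt
Reagents that add atoms: hydrogen peroxide, OO
Why: Molybdate-catalysed peroxide oxidation takes sulfides to sulfones much faster than it epoxidises unactivated alkenes. Methanol as solvent makes any acetal exchange degenerate.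

Step 14
Reactants: 23 methyl 2-{[(4E)-5-{(2R,3R,5S)-3-[(1S)-1,2-dihydroxyethyl]-5-methoxy-4-methylideneoxolan-2-yl}-4-methylpent-4-en-1-yl]sulfonyl}acetate
Product: 25 acyclic sulfonyl ester with C9–OTf and C8–OTBS (6R,7S,8S in target numbering; 23 with the primary OH as triflate and the secondary OH as tert-butyldimethylsilyl ether), via hydroxy triflate 24 (not isolated)
Conditions: Tf2O (1.05 equiv), 2,6-lutidine (4 equiv), CH2Cl2, −78 °C; TBSOTf (1.3 equiv), −78 to −20 °C
Reagents that add atoms: triflic anhydride, O=S(=O)(OS(=O)(=O)C(F)(F)F)C(F)(F)F; tert-butyldimethylsilyl triflate, CC(C)(C)[Si](C)(C)OS(=O)(=O)C(F)(F)F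
Why: Primary-selective triflation at −78 °C followed by silylation of the remaining secondary hydroxyl in the same flask is an established way from a terminal 1,2-diol to a β-silyloxy triflate. 2,6-Lutidine is too weak to ionise the sulfonyl ester, and the silyl triflate at low temperature should leave the mixed acetal alone.

Step 15
Reactants: 25 acyclic sulfonyl ester with C9–OTf and C8–OTBS
Product: 26 eleven-membered cyclic sulfone (S bridges C1 and C10; C10 bears H and CO2Me; 4E; 8-OTBS; 6,7-trans-fused 12-methoxy-11(13)-methylene oxolane; 6R,7S,8R)
Conditions: Cs2CO3 (5 equiv), MeCN, rt, 25 added over 12 h (final ca. 1 mM)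
Reagents that add atoms: none
Why: Intramolecular C-alkylation of a sulfonyl-stabilised ester carbanion under high dilution, the type of closure known for ω-halo sulfanyl- and sulfonylacetates and malonates (11-exo-tet). The triflate compensates for the β-branching at C9, and carbonate ionises only C10–H. C10 forms as an epimerisable centre of no consequence.

Step 16
Reactants: 26 eleven-membered cyclic sulfone
Product: 27 eleven-membered α-chloro sulfone (26 with Cl in place of H on C10)
Conditions: NaH (1.05 equiv), THF, 0 °C; C2Cl6 (1.1 equiv), 0 °C to rt
Reagents that add atoms: hexachloroethane, ClC(Cl)(Cl)C(Cl)(Cl)Cl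
Why: Chlorination of the sulfonyl ester anion with a positive-chlorine donor. One equivalent of base reaches only the doubly activated C10–H, so the halogen is placed regiospecifically, and the alkenes are not attacked by this reagent.

Step 17
Reactants: 27 eleven-membered α-chloro sulfone
Product: 29 ten-membered enoate with masked lactone (methyl ester on C10, C1=C10 ring-cis, 4E, 8-OTBS, 12-methoxy-11(13)-methylene oxolane; 6R,7S,8R), via episulfone 28 (not isolated)
Conditions: t-BuOK (2.2 equiv), THF, −78 to −20 °C; AcOH
Reagents that add atoms: none
Why: Ramberg–Bäcklund reaction used as a one-atom ring contraction. C10 of 27 is quaternary, so t-BuOK can only remove a C1 proton next to the sulfone; the carbanion displaces chloride from C10 with inversion (3-exo-tet), which forms the C1–C10 bond and thus at once the thiirane dioxide ring and the ten-membered carbocycle of 28. If chlorine is first passed from C10 to C1, the ester-stabilised C10 anion closes the same three-membered ring, so both C10 epimers of 27 converge on 28. 28 loses SO2 cheletropically with retention, so its ring fusion becomes the alkene geometry of 29. No stereocentre is made; the selectivity needed is the ring-cis alkene (C2 and C9 on one side, CO2Me opposite C2). The substrate secures it in two ways: the cis-fused episulfone keeps CO2Me away from C2 and leads to the less strained cis-cyclodecene-type ring, and its remaining C1–H is acidic enough for t-BuOK to equilibrate the fusion before extrusion towards this isomer, which is also the geometry preferred by 2-alkyl-2-enoates. The closest known reaction types are the base-induced conversion of α-chloro-α-sulfonyl esters into 2-enoates and the contraction of medium and large cyclic α-halo sulfones to cycloalkenes. Acetal, silyl ether and the other two alkenes are inert to alkoxide, and about two equivalents of base at low temperature with an acidic quench are meant to prevent deprotonation of 29 at C2.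

Step 18
Reactants: 29 ten-membered enoate with masked lactone
Product: 30 ten-membered allylic lactol (29 with OH in place of OMe on C12, anomers)
Conditions: PPTS (0.3 equiv), acetone/H2O 5:1, rt to 40 °C
Reagents that add atoms: water, O
Why: Hydrolysis of a mixed acetal through the allyl-stabilised oxocarbenium ion, which needs only a weak acid. The secondary silyl ether stays on, and the electron-poor C1=C10 alkene is a poor partner for transannular cyclisation.

Step 19
Reactants: 30 ten-membered allylic lactol
Product: 31 8-O-TBS α-methylene lactone (33 with OTBS in place of the methacrylate; 6R,7S,8R)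
Conditions: MnO2 (20 equiv), CH2Cl2, rt
Reagents that add atoms: none
Why: MnO2 oxidation of an allylic lactol to the α-methylene-γ-butyrolactone, the closing stage of the known oxidation of 2-methylene-1,4-diols. The reagent is neutral and touches no other group.

Step 20
Reactants: 31 8-O-TBS α-methylene lactone
Product: 32 C8 alcohol, methyl (6R,7R,8R)-8-hydroxy-12-oxo-6,12-epoxygermacra-1(10),4,11(13)-trien-14-oate (C1=C10 ring-cis, 4E)
Conditions: HF·pyridine, pyridine, THF, 0 °C to rt
Reagents that add atoms: none
Why: Fluoride-mediated cleavage of a secondary silyl ether under buffered, weakly acidic conditions, chosen because basic fluoride would add to C13 or promote acyl transfer to O8.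

Step 21
Reactants: 32 C8 alcohol
Product: 33 target, the 8-methacrylate of 32 (6R,7R,8R)
Conditions: methacrylic anhydride (2 equiv), Et3N, DMAP (0.1 equiv), CH2Cl2, 0 °C to rt
Reagents that add atoms: methacrylic anhydride, C=C(C)C(=O)OC(=O)C(C)=C
Why: DMAP-catalysed acylation of a secondary alcohol with retention at C8. It is run directly on freshly prepared 32 so that the free hydroxyl has little time to attack C12 or C14.

## Compound list

1 | 5-chloropent-1-yne | C#CCCCCl | starting material
2 | (E)-(5-chloro-2-methylpent-1-en-1-yl)dimethylalane | ClCCC/C(C)=C/[Al](C)C | intermediate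
3 | (E)-5-chloro-1-iodo-2-methylpent-1-ene | ClCCC/C(C)=C/I | intermediate
4 | dimethyl (S)-malate | COC(=O)C[C@H](O)C(=O)OC | starting material
5 | allyl bromide | C=CCBr | starting material
6 | dimethyl (2S,3R)-2-hydroxy-3-(prop-2-en-1-yl)butanedioate | COC(=O)[C@H](CC=C)[C@H](O)C(=O)OC | intermediate
7 | dimethyl (2S,3R)-2-hydroxy-3-(2-hydroxyethyl)butanedioate | COC(=O)[C@H](CCO)[C@H](O)C(=O)OC | intermediate
8 | methyl (2S)-2-hydroxy-2-[(3R)-2-oxooxolan-3-yl]acetate | O=C1OCC[C@@H]1[C@H](O)C(=O)OC | intermediate
9 | (3R)-3-[(1S)-1,2-dihydroxyethyl]oxolan-2-one | O=C1OCC[C@@H]1[C@H](O)CO | intermediate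
10 | (3R)-3-[(4S)-2,2-dimethyl-1,3-dioxolan-4-yl]oxolan-2-one | O=C1OCC[C@@H]1[C@H]2COC(C)(C)O2 | intermediate
11 | (3R)-3-[(4S)-2,2-dimethyl-1,3-dioxolan-4-yl]oxolan-2-ol | OC1OCC[C@@H]1[C@H]2COC(C)(C)O2 | intermediate
12 | (E)-(5-chloro-2-methylpent-1-en-1-yl)lithium | ClCCC/C(C)=C/[Li] | intermediate
13 | (3S,4R,5E)-9-chloro-3-[(4S)-2,2-dimethyl-1,3-dioxolan-4-yl]-6-methylnon-5-ene-1,4-diol | ClCCC/C(C)=C/[C@@H](O)[C@H](CCO)[C@H]1COC(C)(C)O1 | intermediate
14 | (4S,5R)-5-[(1E)-5-chloro-2-methylpent-1-en-1-yl]-4-[(4S)-2,2-dimethyl-1,3-dioxolan-4-yl]oxolan-2-ol | ClCCC/C(C)=C/[C@H]1OC(O)C[C@@H]1[C@H]2COC(C)(C)O2 | intermediate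
15 | (4S,5R)-5-[(1E)-5-chloro-2-methylpent-1-en-1-yl]-4-[(4S)-2,2-dimethyl-1,3-dioxolan-4-yl]oxolan-2-one | ClCCC/C(C)=C/[C@H]1OC(=O)C[C@@H]1[C@H]2COC(C)(C)O2 | intermediate
16 | 3-[(dimethylamino)methyl] derivative of 15 | ClCCC/C(C)=C/[C@H]1OC(=O)C(CN(C)C)[C@@H]1[C@H]2COC(C)(C)O2 | intermediate
17 | trimethylammonium iodide derived from 16 | ClCCC/C(C)=C/[C@H]1OC(=O)C(C[N+](C)(C)C)[C@@H]1[C@H]2COC(C)(C)O2.[I-] | intermediate
18 | (4S,5R)-5-[(1E)-5-chloro-2-methylpent-1-en-1-yl]-4-[(4S)-2,2-dimethyl-1,3-dioxolan-4-yl]-3-methylideneoxolan-2-one | ClCCC/C(C)=C/[C@H]1OC(=O)C(=C)[C@@H]1[C@H]2COC(C)(C)O2 | intermediate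
19 | (4S,5R)-5-[(1E)-5-chloro-2-methylpent-1-en-1-yl]-4-[(4S)-2,2-dimethyl-1,3-dioxolan-4-yl]-3-methylideneoxolan-2-ol | ClCCC/C(C)=C/[C@H]1OC(O)C(=C)[C@@H]1[C@H]2COC(C)(C)O2 | intermediate
20 | (1S)-1-{(2R,3R,5S)-2-[(1E)-5-chloro-2-methylpent-1-en-1-yl]-5-methoxy-4-methylideneoxolan-3-yl}ethane-1,2-diol | ClCCC/C(C)=C/[C@H]1O[C@H](OC)C(=C)[C@@H]1[C@H](O)CO | intermediate
21 | methyl thioglycolate | COC(=O)CS | starting material
22 | sulfide, methyl 2-{[(4E)-5-{(2R,3R,5S)-3-[(1S)-1,2-dihydroxyethyl]-5-methoxy-4-methylideneoxolan-2-yl}-4-methylpent-4-en-1-yl]sulfanyl}acetate | COC(=O)CSCCC/C(C)=C/[C@H]1O[C@H](OC)C(=C)[C@@H]1[C@H](O)CO | intermediate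
23 | sulfone corresponding to 22 | COC(=O)CS(=O)(=O)CCC/C(C)=C/[C@H]1O[C@H](OC)C(=C)[C@@H]1[C@H](O)CO | intermediate
24 | primary triflate of 23 with free C8 hydroxyl | COC(=O)CS(=O)(=O)CCC/C(C)=C/[C@H]1O[C@H](OC)C(=C)[C@@H]1[C@H](O)COS(=O)(=O)C(F)(F)F | intermediate
25 | primary triflate, C8 tert-butyldimethylsilyl ether of 23 | COC(=O)CS(=O)(=O)CCC/C(C)=C/[C@H]1O[C@H](OC)C(=C)[C@@H]1[C@H](O[Si](C)(C)C(C)(C)C)COS(=O)(=O)C(F)(F)F | intermediate
26 | eleven-membered cyclic sulfone, C10–H | CC(C)(C)[Si](C)(C)O[C@@H]1CC(C(=O)OC)S(=O)(=O)CCC/C(C)=C/[C@H]2O[C@H](OC)C(=C)[C@@H]21 | intermediate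
27 | eleven-membered α-chloro sulfone | CC(C)(C)[Si](C)(C)O[C@@H]1C[C@@](Cl)(C(=O)OC)S(=O)(=O)CCC/C(C)=C/[C@H]2O[C@H](OC)C(=C)[C@@H]21 | intermediate
28 | cis-fused episulfone (thiirane 1,1-dioxide across C1–C10) | CC(C)(C)[Si](C)(C)O[C@@H]1CC2(C(=O)OC)C(S2(=O)=O)CC/C(C)=C/[C@H]3O[C@H](OC)C(=C)[C@@H]31 | intermediate
29 | ten-membered enoate with lactone masked as allylic lactol methyl ether | CC(C)(C)[Si](C)(C)O[C@@H]1C/C(C(=O)OC)=C\CC/C(C)=C/[C@H]2O[C@H](OC)C(=C)[C@@H]21 | intermediate
30 | ten-membered allylic lactol | CC(C)(C)[Si](C)(C)O[C@@H]1C/C(C(=O)OC)=C\CC/C(C)=C/[C@H]2OC(O)C(=C)[C@@H]21 | intermediate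
31 | 8-O-TBS α-methylene lactone | CC(C)(C)[Si](C)(C)O[C@@H]1C/C(C(=O)OC)=C\CC/C(C)=C/[C@H]2OC(=O)C(=C)[C@@H]21 | intermediate
32 | C8 alcohol | O[C@@H]1C/C(C(=O)OC)=C\CC/C(C)=C/[C@H]2OC(=O)C(=C)[C@@H]21 | intermediate
33 | CNP0317149.1 | C=C(C)C(=O)O[C@@H]1C/C(C(=O)OC)=C\CC/C(C)=C/[C@H]2OC(=O)C(=C)[C@@H]21 | target

## Step count and least certain steps

Total: 21 steps. The longest linear sequence is 20 steps (4 to 33, steps 2–21). Step 1 is the only side branch.

**Step 17 (key step).**
- *What may go wrong.* The alkoxide may attack the chlorine of 27 instead of a C1 proton, because the C10 anion is an excellent leaving group for positive chlorine. This amounts to reductive dechlorination back to the stage of 26, with a chlorinating by-product that could attack C4=C5. Extrusion may also proceed through the trans-fused episulfone, giving the ring-trans alkene. Excess base may deprotonate the product at C2 and deconjugate it.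
- *Fallback.* It sets out from 20 and returns at 29, and it forms the same C1=C10 bond by olefination. One-pot triflation and silylation of 20 gives the chloro triflate F1. The sodium salt of trimethyl phosphonoacetate displaces the triflate to give the phosphonoacetate F2. A Finkelstein exchange gives the iodide F3. Oxidation of the iodide with trimethylamine N-oxide in DMSO gives the aldehyde F4. Intramolecular Horner–Wadsworth–Emmons reaction under Masamune–Roush conditions (LiCl, DBU, MeCN, high dilution) closes the ten-membered ring. For an α-substituted phosphonoacetate this reaction favours CO2Me opposite C2, which is the ring-cis geometry of 29.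

**Step 15 (closure of the thiacycle).**
- *What may go wrong.* Intermolecular alkylation may outrun closure of the strained eleven-membered ring. The β-branched triflate may be lost by solvolysis or elimination during the long addition. The ambident anion may be alkylated on oxygen through a larger and easier ring.
- *Fallback.* It sets out from 20 and returns at 26. It moves the closure to a C–S bond at the unhindered C1. The chloro triflate F1 is alkylated with the lithium enolate of methyl acetate (THF/DMPU, −78 °C) to give the methyl ester F5. The enolate of F5 (LiHMDS) is brominated with NBS to give the α-bromo ester F6. Potassium thioacetate displaces only the activated bromide to give the α-acetylthio ester F7. Methanolysis with K2CO3 in MeOH/DMF with NaI at high dilution frees the thiolate, which closes on C1 to give the cyclic sulfide F8. The molybdate/H2O2 oxidation of step 13 then gives 26. This costs three more steps but relies on a nucleophile that is much faster and on an electrophile that tolerates long reaction times.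

**Step 7 (C6 stereocentre).**
- *What may go wrong.* Facial selectivity may be poor if the internal C12 alkoxide or a dioxolane oxygen coordinates the metal and opposes the Felkin–Anh preference. The aldehyde form may also enolise, with epimerisation at C7.
- *Fallback.* It sets out from 9 and returns at 13. It replaces addition control by hydroxyl-directed reduction. Excess 12 adds once to the lactone carbonyl of 9 at −78 °C to give the keto triol F9. Evans–Saksena reduction (Me4NBH(OAc)3, MeCN/AcOH, −30 °C) delivers hydride from the C8-bound boron and gives the 1,3-anti tetraol F10, in which O6/O8 anti is the relation required. Selective ketalisation of the terminal 1,2-diol (2,2-dimethoxypropane, PPTS) gives 13.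

**Step 20 (release of the C8 hydroxyl).**
- *What may go wrong.* Once the silyl group is lost, the free hydroxyl may attack C12 (translactonisation to O8) or C14 (a new five-membered lactone). Fluoride or pyridine may add to C13.
- *Fallback.* It sets out from 29 and returns at 33. It changes the order so that O8 is acylated while C12 is still masked. TBAF buffered with AcOH converts 29 into the acetal alcohol F11. Methacrylic anhydride with DMAP gives the methacrylate acetal F12. PPTS in aqueous acetone gives the methacrylate lactol F13, and MnO2 oxidises it to 33.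

## Further compounds

F1 | step 17 | chloro triflate, 20 with C9–OTf and C8–OTBS | ClCCC/C(C)=C/[C@H]1O[C@H](OC)C(=C)[C@@H]1[C@H](O[Si](C)(C)C(C)(C)C)COS(=O)(=O)C(F)(F)F
F2 | step 17 | phosphonoacetate, C10 bearing P(O)(OMe)2 and CO2Me, C1 chloride | ClCCC/C(C)=C/[C@H]1O[C@H](OC)C(=C)[C@@H]1[C@H](O[Si](C)(C)C(C)(C)C)CC(C(=O)OC)P(=O)(OC)OC
F3 | step 17 | iodide corresponding to F2 | ICCC/C(C)=C/[C@H]1O[C@H](OC)C(=C)[C@@H]1[C@H](O[Si](C)(C)C(C)(C)C)CC(C(=O)OC)P(=O)(OC)OC
F4 | step 17 | C1 aldehyde phosphonoacetate | O=CCC/C(C)=C/[C@H]1O[C@H](OC)C(=C)[C@@H]1[C@H](O[Si](C)(C)C(C)(C)C)CC(C(=O)OC)P(=O)(OC)OC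
F5 | step 15 | methyl ester with C10H2, C1 chloride | ClCCC/C(C)=C/[C@H]1O[C@H](OC)C(=C)[C@@H]1[C@H](O[Si](C)(C)C(C)(C)C)CCC(=O)OC
F6 | step 15 | α-bromo ester | ClCCC/C(C)=C/[C@H]1O[C@H](OC)C(=C)[C@@H]1[C@H](O[Si](C)(C)C(C)(C)C)CC(Br)C(=O)OC
F7 | step 15 | α-acetylthio ester | ClCCC/C(C)=C/[C@H]1O[C@H](OC)C(=C)[C@@H]1[C@H](O[Si](C)(C)C(C)(C)C)CC(SC(C)=O)C(=O)OC
F8 | step 15 | eleven-membered cyclic sulfide | CC(C)(C)[Si](C)(C)O[C@@H]1CC(C(=O)OC)SCCC/C(C)=C/[C@H]2O[C@H](OC)C(=C)[C@@H]21
F9 | step 7 | keto triol (C6 enone, free O8, O9, O12) | ClCCC/C(C)=C/C(=O)[C@H](CCO)[C@H](O)CO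
F10 | step 7 | 1,3-anti tetraol | ClCCC/C(C)=C/[C@@H](O)[C@H](CCO)[C@H](O)CO
F11 | step 20 | acetal alcohol, 29 without the silyl group | O[C@@H]1C/C(C(=O)OC)=C\CC/C(C)=C/[C@H]2O[C@H](OC)C(=C)[C@@H]21
F12 | step 20 | methacrylate acetal | C=C(C)C(=O)O[C@@H]1C/C(C(=O)OC)=C\CC/C(C)=C/[C@H]2O[C@H](OC)C(=C)[C@@H]21
F13 | step 20 | methacrylate lactol | C=C(C)C(=O)O[C@@H]1C/C(C(=O)OC)=C\CC/C(C)=C/[C@H]2OC(O)C(=C)[C@@H]21
A1 | alternative 1 | open-chain (E)-alkenyl iodide C6 aldehyde with C12 methyl ester | I/C=C(C)/CC/C=C(C(=O)OC)\C[C@@H](O[Si](C)(C)C(C)(C)C)[C@@H](CC(=O)OC)C=O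
A2 | alternative 1 | bicyclic lactone lacking C13 | CC(C)(C)[Si](C)(C)O[C@@H]1C/C(C(=O)OC)=C\CC/C(C)=C/[C@H]2OC(=O)C[C@@H]21
A3 | alternative 2 | 3-(bromomethyl)butenolide tethered to the C8 aldehyde | BrCC1=C[C@H](OC1=O)/C=C(C)/CC/C=C(C(=O)OC)\CC=O
A4 | alternative 2 | C8 alcohol, identical with 32 | O[C@@H]1C/C(C(=O)OC)=C\CC/C(C)=C/[C@H]2OC(=O)C(=C)[C@@H]21
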